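**Retrosynthetic overview**
- The chain ester is cut first (Mitsunobu esterification with ferulic acid), and the C3 hydroxymethyl group is traced back to a C3 methyl ester on the trans-2-aryl-2,3-dihydrobenzofuran.
- The strategy rests on one feature: C3 of the dihydrofuran ring carries exactly one exocyclic carbon and is bonded to C3a of ring A. The bond C3–C3a can therefore be made by shifting ring A carbon C4a from C4 to C3 of a (2R)-2-arylchroman-4-one; C4 becomes the ester carbon and the pyranone contracts to the dihydrofuran.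
- The flavanone comes from enantioselective conjugate addition of an arylboronic acid (ring B, phenol masked as mesylate) to a 6-alkyl-8-methoxychromone; this sets C2, and the rearrangement then sets C3.
- Ring order: ring A is bought as 2-hydroxy-3-methoxyacetophenone, the pyranone is closed on it, the benzyloxypropyl chain is attached by B-alkyl Suzuki–Miyaura coupling, ring B is added at C2, and the dihydrofuran ring is formed last by ring contraction.

Key step: step 7

Assumption: (S)-t-BuPyOx is taken to deliver the aryl group to the face of chromone C2 that gives the 2R flavanone, by analogy with its sense of induction on cyclic enones; if the sense is opposite, (R)-t-BuPyOx is used and nothing else changes.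

Step 1
Reactants: 1 1-(2-hydroxy-3-methoxyphenyl)ethan-1-one
Product: 2 1-(5-bromo-2-hydroxy-3-methoxyphenyl)ethan-1-one
Conditions: NBS (1.05 equiv), MeCN, 0 °C to rt
Reagents that add atoms: N-bromosuccinimide, O=C1CCC(=O)N1Br
Why: Electrophilic aromatic bromination; the free phenol directs to its para position C5, which is also meta to the acetyl group, and both ortho positions of the phenol are already substituted.

Step 2
Reactants: 2 1-(5-bromo-2-hydroxy-3-methoxyphenyl)ethan-1-one
Product: 4 6-bromo-8-methoxy-4H-chromen-4-one, via enaminone 3 (not isolated)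
Conditions: DMF-DMA (1.5 equiv), toluene, 100 °C; concentrate; then conc. HCl, CH2Cl2, 40 °C
Reagents that add atoms: N,N-dimethylformamide dimethyl acetal, COC(OC)N(C)C
Why: Condensation of the methyl ketone with the amide acetal gives the enaminone, and acid-promoted addition of the phenol with loss of dimethylamine closes the pyranone (the standard chromone synthesis from 2-hydroxyacetophenones).

Step 3
Reactants: 4 6-bromo-8-methoxy-4H-chromen-4-one; 5 allyl benzyl ether
Product: 7 6-[3-(benzyloxy)propyl]-8-methoxy-4H-chromen-4-one, via alkylborane 6 (not isolated)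
Conditions: 5 (1.3 equiv), 9-BBN (0.5 M in THF, 1.25 equiv), 0 °C to rt; then 4, Pd(dppf)Cl2 (5 mol%), K3PO4 (3 M aq.), DMF, 50 °C, degassed
Reagents that add atoms: none
Why: Anti-Markovnikov hydroboration of the terminal alkene with 9-BBN followed by B-alkyl Suzuki–Miyaura coupling with the aryl bromide; a phosphate base at moderate temperature should leave the pyranone closed, and the alkene is kept in slight excess so that no B–H remains to reduce the chromone.

Step 4
Reactants: 8 2-methoxy-4-(4,4,5,5-tetramethyl-1,3,2-dioxaborolan-2-yl)phenol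
Product: 9 2-methoxy-4-(4,4,5,5-tetramethyl-1,3,2-dioxaborolan-2-yl)phenyl methanesulfonate
Conditions: MsCl (1.2 equiv), Et3N (1.5 equiv), CH2Cl2, 0 °C
Reagents that add atoms: methanesulfonyl chloride, CS(=O)(=O)Cl
Why: O-Sulfonylation of the phenol; the pinacol boronate is inert under these conditions.

Step 5
Reactants: 9 2-methoxy-4-(4,4,5,5-tetramethyl-1,3,2-dioxaborolan-2-yl)phenyl methanesulfonate
Product: 10 [3-methoxy-4-(methylsulfonyloxy)phenyl]boronic acid
Conditions: NaIO4 (3 equiv), NH4OAc (3 equiv), acetone/H2O 1:1, rt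
Reagents that add atoms: water, O
Why: Oxidative cleavage of the liberated pinacol by periodate drives hydrolysis of the boronate ester to the boronic acid at near-neutral pH, which the aryl mesylate tolerates.

Step 6
Reactants: 7 6-[3-(benzyloxy)propyl]-8-methoxy-4H-chromen-4-one; 10 [3-methoxy-4-(methylsulfonyloxy)phenyl]boronic acid
Product: 11 (2R)-6-[3-(benzyloxy)propyl]-8-methoxy-2-[3-methoxy-4-(methylsulfonyloxy)phenyl]chroman-4-one
Conditions: 10 (2 equiv), Pd(OCOCF3)2 (5 mol%), (S)-t-BuPyOx (6 mol%), NH4PF6 (30 mol%), H2O (5 equiv), ClCH2CH2Cl, 60 °C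
Reagents that add atoms: none
Why: Asymmetric conjugate addition of an arylboronic acid to a chromone under cationic divalent palladium with a pyridine-oxazoline ligand: transmetalation, enantioface-selective insertion of C2=C3 into the aryl–palladium bond and protonolysis by water set C2 as R under ligand control, and the non-basic medium avoids retro-oxa-Michael opening of the flavanone.

Step 7
Reactants: 11 (2R)-6-[3-(benzyloxy)propyl]-8-methoxy-2-[3-methoxy-4-(methylsulfonyloxy)phenyl]chroman-4-one
Product: 14 methyl (2R,3R)-5-[3-(benzyloxy)propyl]-7-methoxy-2-[3-methoxy-4-(methylsulfonyloxy)phenyl]-2,3-dihydrobenzofuran-3-carboxylate, via enol ether 12 (not isolated), via C3 iodane 13 (not isolated)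
Conditions: PhI(OAc)2 (1.3 equiv), conc. H2SO4 (0.5 equiv), HC(OMe)3, rt to 40 °C; aqueous work-up
Reagents that add atoms: trimethyl orthoformate, COC(OC)OC
Why: Acid and orthoformate turn the C4 ketone into enol ether 12; the activated trivalent iodine reagent then attacks C3 on the face opposite the C2 aryl group while methanol closes C4 to the ketal, giving iodane 13 whose C3–I bond is equatorial and so antiperiplanar to the ring bond C4–C4a. The ketal oxygens push ring A carbon C4a from C4 to C3 as iodobenzene leaves, which forms the bond C3–C3a, and the dimethoxycarbenium ion left at C4 ends as the methyl ester on work-up. The closest known reaction type is the oxidative ring contraction of flavanones with trivalent iodine in acidic trimethyl orthoformate, a 1,2-aryl shift of the kind that converts aryl ketones into 2-arylalkanoates. The dihydrofuran ring is not closed by a cyclisation but arises by contraction of the six-membered pyranone through a bridged phenonium-type transition state, formally a 3-exo attack of the arene ipso carbon on C3 followed by cleavage of C4–C4a. C2 is not touched and keeps its configuration, while C3 is set by the substrate: iodine enters anti to the C2 aryl group and is displaced with inversion, which places the ester trans to that group, and the enolisable ester is also the more stable epimer. The step needs migration of ring A to outrun migration of the 2-aryl group (isoflavone) and simple dehydrogenation (flavone): the ring oxygen O1 ortho to C4a stabilises the bridged cation, the para mesylate and meta methoxy group make the 2-aryl group a poor migrator, and in the half-chair with the 2-aryl group equatorial that group is gauche, not anti, to the C3–I bond.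

Step 8
Reactants: 14 methyl (2R,3R)-5-[3-(benzyloxy)propyl]-7-methoxy-2-[3-methoxy-4-(methylsulfonyloxy)phenyl]-2,3-dihydrobenzofuran-3-carboxylate
Product: 15 4-[(2R,3S)-5-[3-(benzyloxy)propyl]-3-(hydroxymethyl)-7-methoxy-2,3-dihydrobenzofuran-2-yl]-2-methoxyphenyl methanesulfonate
Conditions: LiBH4 (2 equiv), THF, 0 °C to rt
Reagents that add atoms: none
Why: Chemoselective hydride reduction of the methyl ester by LiBH4, which leaves the aryl sulfonate and the benzyl ether untouched and does not affect C2 or C3 (the descriptor at C3 changes by priority only).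

Step 9
Reactants: 15 4-[(2R,3S)-5-[3-(benzyloxy)propyl]-3-(hydroxymethyl)-7-methoxy-2,3-dihydrobenzofuran-2-yl]-2-methoxyphenyl methanesulfonate
Product: 16 4-[(2R,3S)-5-[3-(benzyloxy)propyl]-3-[(tert-butyldimethylsilyloxy)methyl]-7-methoxy-2,3-dihydrobenzofuran-2-yl]-2-methoxyphenyl methanesulfonate
Conditions: TBSCl (1.3 equiv), imidazole (2.5 equiv), DMF, rt
Reagents that add atoms: tert-butyldimethylsilyl chloride, CC(C)(C)[Si](C)(C)Cl
Why: Silylation of the only free hydroxyl group, so that the C3 hydroxymethyl group stays masked when the chain alcohol is later esterified.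

Step 10
Reactants: 16 4-[(2R,3S)-5-[3-(benzyloxy)propyl]-3-[(tert-butyldimethylsilyloxy)methyl]-7-methoxy-2,3-dihydrobenzofuran-2-yl]-2-methoxyphenyl methanesulfonate
Product: 17 4-[(2R,3S)-5-[3-(benzyloxy)propyl]-3-[(tert-butyldimethylsilyloxy)methyl]-7-methoxy-2,3-dihydrobenzofuran-2-yl]-2-methoxyphenol
Conditions: LiN(iPr)2 (LDA, 2.5 equiv), THF, −78 to 0 °C; aq. NH4Cl
Reagents that add atoms: none
Why: Base-induced cleavage of the aryl mesylate: the amide deprotonates the sulfonyl methyl group and the phenoxide is expelled (E1cB with loss of sulfene); with the ester gone and no free hydroxyl present, the substrate offers no other acidic or electrophilic site.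

Step 11
Reactants: 17 4-[(2R,3S)-5-[3-(benzyloxy)propyl]-3-[(tert-butyldimethylsilyloxy)methyl]-7-methoxy-2,3-dihydrobenzofuran-2-yl]-2-methoxyphenol
Product: 18 3-[(2R,3S)-3-[(tert-butyldimethylsilyloxy)methyl]-2-(4-hydroxy-3-methoxyphenyl)-7-methoxy-2,3-dihydrobenzofuran-5-yl]propan-1-ol
Conditions: H2 (1 atm), Pd/C (10 wt%), EtOAc, rt, stopped at full conversion
Reagents that add atoms: none
Why: Catalytic hydrogenolysis of the primary benzyl ether; a neutral aprotic solvent and low pressure should keep the silyl ether and the benzylic C2–O1 bond of the dihydrofuran intact.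

Step 12
Reactants: 18 3-[(2R,3S)-3-[(tert-butyldimethylsilyloxy)methyl]-2-(4-hydroxy-3-methoxyphenyl)-7-methoxy-2,3-dihydrobenzofuran-5-yl]propan-1-ol; 19 ferulic acid
Product: 20 3-[(2R,3S)-3-[(tert-butyldimethylsilyloxy)methyl]-2-(4-hydroxy-3-methoxyphenyl)-7-methoxy-2,3-dihydrobenzofuran-5-yl]propyl (E)-3-(4-hydroxy-3-methoxyphenyl)prop-2-enoate
Conditions: 19 (1.3 equiv), PPh3 (1.2 equiv), DIAD (1.2 equiv), THF, 0 °C to rt
Reagents that add atoms: none
Why: Mitsunobu esterification: the primary alcohol is activated as its alkoxyphosphonium salt and displaced by the carboxylate, the only pronucleophile acidic enough to protonate the betaine, so the two free phenols need no protection and the E alkene is not disturbed.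

Step 13
Reactants: 20 3-[(2R,3S)-3-[(tert-butyldimethylsilyloxy)methyl]-2-(4-hydroxy-3-methoxyphenyl)-7-methoxy-2,3-dihydrobenzofuran-5-yl]propyl (E)-3-(4-hydroxy-3-methoxyphenyl)prop-2-enoate
Product: 21 3-[(2R,3S)-2-(4-hydroxy-3-methoxyphenyl)-3-(hydroxymethyl)-7-methoxy-2,3-dihydrobenzofuran-5-yl]propyl (E)-3-(4-hydroxy-3-methoxyphenyl)prop-2-enoate
Conditions: HF·pyridine, pyridine/THF, 0 °C to rt
Reagents that add atoms: none
Why: Fluoride-mediated cleavage of the primary silyl ether under buffered, non-basic conditions that should spare the cinnamate ester, the phenols and both stereocentres.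

**Compound list**
1 | 1-(2-hydroxy-3-methoxyphenyl)ethan-1-one | CC(=O)c1cccc(OC)c1O | starting material
2 | 1-(5-bromo-2-hydroxy-3-methoxyphenyl)ethan-1-one | CC(=O)c1cc(Br)cc(OC)c1O | intermediate
3 | (E)-1-(5-bromo-2-hydroxy-3-methoxyphenyl)-3-(dimethylamino)prop-2-en-1-one (enaminone, not isolated) | CN(C)/C=C/C(=O)c1cc(Br)cc(OC)c1O | intermediate
4 | 6-bromo-8-methoxy-4H-chromen-4-one | O=c1ccoc2c(OC)cc(Br)cc12 | intermediate
5 | allyl benzyl ether | C=CCOCc1ccccc1 | starting material
6 | 9-[3-(benzyloxy)propyl]-9-borabicyclo[3.3.1]nonane (alkylborane, not isolated) | c1ccccc1COCCCB1C2CCCC1CCC2 | intermediate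
7 | 6-[3-(benzyloxy)propyl]-8-methoxy-4H-chromen-4-one | O=c1ccoc2c(OC)cc(CCCOCc3ccccc3)cc12 | intermediate
8 | 2-methoxy-4-(4,4,5,5-tetramethyl-1,3,2-dioxaborolan-2-yl)phenol | COc1cc(B2OC(C)(C)C(C)(C)O2)ccc1O | starting material
9 | 2-methoxy-4-(4,4,5,5-tetramethyl-1,3,2-dioxaborolan-2-yl)phenyl methanesulfonate | COc1cc(B2OC(C)(C)C(C)(C)O2)ccc1OS(C)(=O)=O | intermediate
10 | [3-methoxy-4-(methylsulfonyloxy)phenyl]boronic acid | COc1cc(B(O)O)ccc1OS(C)(=O)=O | intermediate
11 | (2R)-6-[3-(benzyloxy)propyl]-8-methoxy-2-[3-methoxy-4-(methylsulfonyloxy)phenyl]chroman-4-one | O=C1C[C@H](c2ccc(OS(C)(=O)=O)c(OC)c2)Oc2c(OC)cc(CCCOCc3ccccc3)cc12 | intermediate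
12 | (2R)-6-[3-(benzyloxy)propyl]-4,8-dimethoxy-2-[3-methoxy-4-(methylsulfonyloxy)phenyl]-2H-chromene (enol ether, not isolated) | COC1=C[C@H](c2ccc(OS(C)(=O)=O)c(OC)c2)Oc2c(OC)cc(CCCOCc3ccccc3)cc12 | intermediate
13 | 4,4-dimethyl ketal of 11 carrying an acetoxy(phenyl)iodanyl group at C3, trans to the C2 aryl group (not isolated) | COC1(OC)[C@@H](I(OC(C)=O)c2ccccc2)[C@H](c2ccc(OS(C)(=O)=O)c(OC)c2)Oc2c(OC)cc(CCCOCc3ccccc3)cc12 | intermediate
14 | methyl (2R,3R)-5-[3-(benzyloxy)propyl]-7-methoxy-2-[3-methoxy-4-(methylsulfonyloxy)phenyl]-2,3-dihydrobenzofuran-3-carboxylate (2,3-trans) | c1ccccc1COCCCc2cc(OC)c3c(c2)[C@@H](C(=O)OC)[C@H](c2ccc(OS(C)(=O)=O)c(OC)c2)O3 | intermediate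
15 | 4-[(2R,3S)-5-[3-(benzyloxy)propyl]-3-(hydroxymethyl)-7-methoxy-2,3-dihydrobenzofuran-2-yl]-2-methoxyphenyl methanesulfonate | c1ccccc1COCCCc2cc(OC)c3c(c2)[C@@H](CO)[C@H](c2ccc(OS(C)(=O)=O)c(OC)c2)O3 | intermediate
16 | 4-[(2R,3S)-5-[3-(benzyloxy)propyl]-3-[(tert-butyldimethylsilyloxy)methyl]-7-methoxy-2,3-dihydrobenzofuran-2-yl]-2-methoxyphenyl methanesulfonate | c1ccccc1COCCCc2cc(OC)c3c(c2)[C@@H](CO[Si](C)(C)C(C)(C)C)[C@H](c2ccc(OS(C)(=O)=O)c(OC)c2)O3 | intermediate
17 | 4-[(2R,3S)-5-[3-(benzyloxy)propyl]-3-[(tert-butyldimethylsilyloxy)methyl]-7-methoxy-2,3-dihydrobenzofuran-2-yl]-2-methoxyphenol | c1ccccc1COCCCc2cc(OC)c3c(c2)[C@@H](CO[Si](C)(C)C(C)(C)C)[C@H](c2ccc(O)c(OC)c2)O3 | intermediate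
18 | 3-[(2R,3S)-3-[(tert-butyldimethylsilyloxy)methyl]-2-(4-hydroxy-3-methoxyphenyl)-7-methoxy-2,3-dihydrobenzofuran-5-yl]propan-1-ol | OCCCc1cc(OC)c2c(c1)[C@@H](CO[Si](C)(C)C(C)(C)C)[C@H](c1ccc(O)c(OC)c1)O2 | intermediate
19 | ferulic acid, (E)-3-(4-hydroxy-3-methoxyphenyl)prop-2-enoic acid | COc1cc(/C=C/C(=O)O)ccc1O | starting material
20 | 3-[(2R,3S)-3-[(tert-butyldimethylsilyloxy)methyl]-2-(4-hydroxy-3-methoxyphenyl)-7-methoxy-2,3-dihydrobenzofuran-5-yl]propyl (E)-3-(4-hydroxy-3-methoxyphenyl)prop-2-enoate | COc1cc(/C=C/C(=O)OCCCc2cc(OC)c3c(c2)[C@@H](CO[Si](C)(C)C(C)(C)C)[C@H](c2ccc(O)c(OC)c2)O3)ccc1O | intermediate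
21 | 3-[(2R,3S)-2-(4-hydroxy-3-methoxyphenyl)-3-(hydroxymethyl)-7-methoxy-2,3-dihydrobenzofuran-5-yl]propyl (E)-3-(4-hydroxy-3-methoxyphenyl)prop-2-enoate | COc1cc(/C=C/C(=O)OCCCc2cc(OC)c3c(c2)[C@@H](CO)[C@H](c2ccc(O)c(OC)c2)O3)ccc1O | target

**Step count and risks**
Total step count: 13. Longest linear sequence: 11 steps (steps 1–3 and 6–13, from compound 1); steps 4 and 5 form the two-step side branch to the boronic acid.

Steps most likely to fail:

1. Step 7. Migration of the 2-aryl group instead of ring A, plain dehydrogenation to the flavone, or electrophilic attack of the oxidant on the electron-rich ring A could divert material from the ring contraction. The fallback reaches the same bond by a carbene pathway in which only the acyl-bound ring A carbon can migrate. It sets out from 11: the lithium enolate (LiN(SiMe3)2, THF, −78 °C) would be acylated with 2,2,2-trifluoroethyl trifluoroacetate to the 3-trifluoroacetyl flavanone F1, and detrifluoroacetylative diazo transfer (MsN3, Et3N, MeCN, water) would give the 3-diazoflavanone F2. Irradiation at 365 nm in methanol should trigger a Wolff rearrangement to the ring-contracted ketene F3, which methanol traps as the ester. Protonation may give the cis ester F4 beside the trans ester; catalytic DBU in CH2Cl2 would equilibrate the mixture at C3, and the fallback returns to the route at 14.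

2. Step 6. Facial discrimination by the ligand may be insufficient for this 8-methoxy chromone, or slow retro-oxa-Michael opening may erode the configuration at C2. The fallback separates the enantiomers by reduction. It sets out from 7 and 10: the same addition with achiral 2,2'-bipyridine as ligand would give the racemic flavanone F5. Asymmetric transfer hydrogenation with RuCl(p-cymene)(TsDPEN) and HCO2H/Et3N, run as a kinetic resolution with the catalyst enantiomer that consumes the 2S ketone, would reduce that enantiomer to the cis-(2S,4S)-flavan-4-ol F6 and leave the 2R ketone, which is separated and re-enters the route at 11.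

3. Step 11. Hydrogenolysis may go on to cleave the benzylic C2–O1 bond of the dihydrofuran, which the free para-phenol on the 2-aryl group activates. The fallback removes the benzyl group while the mesylate still keeps the 2-aryl group electron-poor. It sets out from 16: hydrogenolysis under the conditions of step 11 would give the chain alcohol F7. Transient silylation (TMSCl, Et3N, CH2Cl2) to the trimethylsilyl ether F8 keeps the alkoxide away from the sulfene formed in the next operation; cleavage of the mesylate with LiN(iPr)2 as in step 10 and a mild acidic work-up (citric acid, MeOH), which removes only the trimethylsilyl group, would return to the route at 18.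

**Further compounds**
F1 | step 7 | (2R)-6-[3-(benzyloxy)propyl]-8-methoxy-2-[3-methoxy-4-(methylsulfonyloxy)phenyl]-3-(trifluoroacetyl)chroman-4-one (C3 epimers and enol) | O=C1C(C(=O)C(F)(F)F)[C@H](c2ccc(OS(C)(=O)=O)c(OC)c2)Oc2c(OC)cc(CCCOCc3ccccc3)cc12
F2 | step 7 | (2S)-6-[3-(benzyloxy)propyl]-3-diazo-8-methoxy-2-[3-methoxy-4-(methylsulfonyloxy)phenyl]chroman-4-one (C2 arranged as in 11; the descriptor changes by priority only) | O=C1C(=[N+]=[N-])[C@H](c2ccc(OS(C)(=O)=O)c(OC)c2)Oc2c(OC)cc(CCCOCc3ccccc3)cc12
F3 | step 7 | ketene: 5-[3-(benzyloxy)propyl]-7-methoxy-2-[3-methoxy-4-(methylsulfonyloxy)phenyl]-3-(oxomethylidene)-2,3-dihydrobenzofuran, C2 arranged as in 14 | O=C=C1[C@H](c2ccc(OS(C)(=O)=O)c(OC)c2)Oc2c(OC)cc(CCCOCc3ccccc3)cc12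
F4 | step 7 | methyl (2R,3S)-5-[3-(benzyloxy)propyl]-7-methoxy-2-[3-methoxy-4-(methylsulfonyloxy)phenyl]-2,3-dihydrobenzofuran-3-carboxylate (2,3-cis) | c1ccccc1COCCCc2cc(OC)c3c(c2)[C@H](C(=O)OC)[C@H](c2ccc(OS(C)(=O)=O)c(OC)c2)O3
F5 | step 6 | racemic 6-[3-(benzyloxy)propyl]-8-methoxy-2-[3-methoxy-4-(methylsulfonyloxy)phenyl]chroman-4-one | O=C1CC(c2ccc(OS(C)(=O)=O)c(OC)c2)Oc2c(OC)cc(CCCOCc3ccccc3)cc12
F6 | step 6 | (2S,4S)-6-[3-(benzyloxy)propyl]-8-methoxy-2-[3-methoxy-4-(methylsulfonyloxy)phenyl]chroman-4-ol (2,4-cis) | O[C@H]1C[C@@H](c2ccc(OS(C)(=O)=O)c(OC)c2)Oc2c(OC)cc(CCCOCc3ccccc3)cc12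
F7 | step 11 | 4-[(2R,3S)-3-[(tert-butyldimethylsilyloxy)methyl]-5-(3-hydroxypropyl)-7-methoxy-2,3-dihydrobenzofuran-2-yl]-2-methoxyphenyl methanesulfonate | OCCCc1cc(OC)c2c(c1)[C@@H](CO[Si](C)(C)C(C)(C)C)[C@H](c1ccc(OS(C)(=O)=O)c(OC)c1)O2
F8 | step 11 | 4-[(2R,3S)-3-[(tert-butyldimethylsilyloxy)methyl]-7-methoxy-5-[3-(trimethylsilyloxy)propyl]-2,3-dihydrobenzofuran-2-yl]-2-methoxyphenyl methanesulfonate | C[Si](C)(C)OCCCc1cc(OC)c2c(c1)[C@@H](CO[Si](C)(C)C(C)(C)C)[C@H](c1ccc(OS(C)(=O)=O)c(OC)c1)O2
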